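Ring B (C-3a′, C-4′, C-5′, C-6′, C-7′, C-7a′) is disconnected at C-3a′–C-4′. The plan exploits the 1,4-relationship of the two carbinol carbons C-1′ and C-4′ across the ring-fusion bond C-3a′–C-7a′: both are carried as ketones, and the C-4′ carbonyl is first bonded to C-7a′, where a 1,3-diketone is easy to assemble. Ring B therefore starts as the five-membered ring B′ (C-4′ to C-7a′), spiro-fused to ring C. A Dowd–Beckwith 1,2-acyl shift to a C-3a′ radical inserts C-3a′ into ring B′ and turns the spiro junction into the B/C fusion. The precursor is a dispiro triketone made from the diprenylated acylphloroglucinol, formaldehyde and a 2-(chloroacetyl)cyclopentanone.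

Key step: step 5

Remark: ring A is written throughout as the enol tautomer of the target SMILES. Locants: ring A C-1 (spiro carbon, identical with C-6′) to C-6; hydrindane C-1′ to C-7a′; "future" locants are used before the hydrindane exists.

Step 1
Reactants: 1 1-(2,4,6-trihydroxyphenyl)ethan-1-one; 2 1-bromo-3-methylbut-2-ene (prenyl bromide)
Product: 3 2-acetyl-3,5-dihydroxy-4,4-bis(3-methylbut-2-en-1-yl)cyclohexa-2,5-dien-1-one
Conditions: NaOMe (2.2 equiv), 2 (2.1 equiv), MeOH, 0 °C to rt
Reagents that add atoms: none
Why: Base-mediated alkylative dearomatisation, in which the second prenyl group enters at the ring carbon that already carries the first, should give the gem-diprenyl vinylogous acid with one nucleophilic ring CH left.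

Step 2
Reactants: 4 cyclopent-2-en-1-one
Product: 6 racemic trans-2-(chloroacetyl)-3-(phenylselanyl)cyclopentan-1-one, via silyl enol ether 5 (not isolated)
Conditions: PhSeSiMe3, TMSOTf (5 mol%), CH2Cl2, −78 °C; then ClCH2COCl, ZnCl2 (10 mol%), 0 °C
Reagents that add atoms: phenyl trimethylsilyl selenide C[Si](C)(C)[Se]c1ccccc1; chloroacetyl chloride ClCC(Cl)=O
Why: Conjugate addition of the silyl selenide gives the regiodefined silyl enol ether 5, and its ZnCl2-mediated C-acylation (Mukaiyama-type acylation of a silyl enol ether) places the chloroacetyl group between the ketone and the selenide-bearing carbon.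

Step 3
Reactants: 3 the diprenyl vinylogous acid of step 1; 6 the selenide diketone of step 2
Product: 8 2-acetyl-6-{[(1R,2R)-1-(chloroacetyl)-5-oxo-2-(phenylselanyl)cyclopentyl]methyl}-3,5-dihydroxy-4,4-bis(3-methylbut-2-en-1-yl)cyclohexa-2,5-dien-1-one, via alkylidene trione 7 (not isolated)
Conditions: (CH2O)n, (R)-TRIP (chiral BINOL-derived phosphoric acid, 10 mol%; its enantiomer if the sense of induction requires), 6 (1.3 equiv), 4 Å MS, CHCl3, 40 °C
Reagents that add atoms: formaldehyde (as paraformaldehyde) C=O
Why: Condensation of 3 with formaldehyde should give the quinone-methide-like alkylidene 7, to which the enol of 6 adds in a phosphoric-acid-controlled Michael addition; because the selenide centre of 6 epimerises by reversible PhSeH elimination–addition, both enantiomers of 6 should funnel (dynamic kinetic resolution) into the adduct with the quaternary centre (future C-7a′) R and the new CH2 anti to selenium.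

Step 4
Reactants: 8 the Michael adduct of step 3
Product: 9 dispiro triketone: (4R,5R)-4-(phenylselanyl)spiro[4.4]nonane-1,6-dione whose C-8 is the spiro carbon C-6 of ring A (2-acetyl-3-hydroxy-4,4-bis(3-methylbut-2-en-1-yl)cyclohex-2-ene-1,5-dione); both configurations at the ring A spiro carbon
Conditions: K2CO3, NaI (cat.), acetone, 0 °C to rt
Reagents that add atoms: none
Why: Intramolecular 5-exo-tet C-alkylation of the 2-alkyl-1,3-dione enolate by the α-chloro ketone closes ring B′ (O-alkylation would need a seven-membered ring); the ring A spiro carbon forms without control and is corrected in step 7.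

Step 5
Reactants: 9 the dispiro triketone of step 4
Product: 10 spiro diketone: ring A spiro (C-1 = C-6′) to (3a′R)-octahydro-1H-indene-1′,4′-dione; both configurations at C-7a′ and at C-1
Conditions: Bu3SnH (1.3 equiv, slow addition), AIBN (cat.), PhH, 80 °C, 0.005 M
Reagents that add atoms: none
Why: Bu3Sn• abstracts PhSe to give the secondary C-3a′ radical, which adds 3-exo-trig to the ring B′ carbonyl C-4′; the cyclopropyloxy radical then cleaves its C-4′–C-7a′ bond to the tertiary, ketone-stabilised C-7a′ radical, which Bu3SnH reduces (Dowd–Beckwith ring expansion, a radical 1,2-acyl shift). Ring B is thereby formed six-membered by 3-exo-trig closure followed by β-scission, that is, ring B′ is enlarged by insertion of C-3a′, while ring C is untouched and the spiro junction becomes the B/C ring fusion. The new stereocentre C-3a′ is set by the quaternary spiro centre C-7a′, because the migrating carbonyl can only be delivered on the face of ring C on which it is held (chirality transfer); C-7a′ is set by hydrogen transfer without control and is equilibrated in step 7. Attack on the ring C carbonyl is excluded because it would build a bicyclo[2.1.0]pentane, and β-scission towards C-5′ would give an unstabilised primary radical. Rearrangement must outrun direct reduction of the C-3a′ radical, which slow addition of Bu3SnH at high dilution should secure.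

Step 6
Reactants: 10 the spiro diketone of step 5
Product: 11 (3a′R,4′S)-4′-hydroxy-4′-methyl derivative of 10 with the 1′-ketone retained; both configurations at C-7a′ and at C-1
Conditions: MeTi(OiPr)3 (2.5 equiv), THF, −30 to 0 °C
Reagents that add atoms: methyltitanium triisopropoxide C[Ti](OC(C)C)(OC(C)C)OC(C)C
Why: The six-membered ring ketone should react much faster than the cyclopentanone with the non-basic organotitanium reagent (Reetz addition, no epimerisation at C-3a′), and methyl should enter from the equatorial, convex face because the axial face is blocked by the axial ring A carbonyl on C-6′, placing the C-4′ hydroxyl anti to H-3a′.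

Step 7
Reactants: 11 the mono-carbinol of step 6
Product: 12 (1S,3a′R,4′S,7a′S)-3-acetyl-4,4′-dihydroxy-4′-methyl-5,5-bis(3-methylbut-2-en-1-yl)octahydrospiro[cyclohex-3-ene-1,6′-indene]-1′,2,6-trione
Conditions: DBU, CH2Cl2, rt
Reagents that add atoms: none
Why: Reversible retro-Michael/Michael cleavage of the C-1–C-7′ bond and enolisation at C-7a′ should equilibrate both centres to the trans-fused isomer in which the bulky diprenyl flank of ring A is equatorial and the acetyl-side carbonyl C-2 is axial, hydrogen-bonded to the axial C-4′ hydroxyl (thermodynamic control; C-3a′ and C-4′ cannot epimerise).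

Step 8
Reactants: 12 the equilibrated keto-carbinol of step 7
Product: 13 (1S,1′R,3a′R,4′S,7a′S)-3-acetyl-1′,4,4′-trihydroxy-1′,4′-dimethyl-5,5-bis(3-methylbut-2-en-1-yl)octahydrospiro[cyclohex-3-ene-1,6′-indene]-2,6-dione (target)
Conditions: MeMgBr (6 equiv), THF, −40 to 0 °C
Reagents that add atoms: methylmagnesium bromide C[Mg]Br
Why: Grignard 1,2-addition to the remaining cyclopentanone, delivered from the α-face by the magnesium alkoxide of the axial C-4′ hydroxyl (chelation-directed addition), should place methyl cis to H-7a′ and the hydroxyl cis to C-7′.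

Compound list
1 | 1-(2,4,6-trihydroxyphenyl)ethan-1-one | CC(=O)c1c(O)cc(O)cc1O | starting material
2 | 1-bromo-3-methylbut-2-ene (prenyl bromide) | CC(C)=CCBr | starting material
3 | 2-acetyl-3,5-dihydroxy-4,4-bis(3-methylbut-2-en-1-yl)cyclohexa-2,5-dien-1-one | CC(=O)C1=C(O)C(CC=C(C)C)(CC=C(C)C)C(O)=CC1=O | intermediate
4 | cyclopent-2-en-1-one | O=C1C=CCC1 | starting material
5 | racemic 3-(phenylselanyl)-1-(trimethylsilyloxy)cyclopent-1-ene | C[Si](C)(C)OC1=CC([Se]c2ccccc2)CC1 | intermediate
6 | racemic trans-2-(chloroacetyl)-3-(phenylselanyl)cyclopentan-1-one (enolised β-diketone, selenide centre labile) | O=C1CCC([Se]c2ccccc2)C1C(=O)CCl | intermediate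
7 | 2-acetyl-3-hydroxy-6-methylidene-4,4-bis(3-methylbut-2-en-1-yl)cyclohex-2-ene-1,5-dione | CC(=O)C1=C(O)C(CC=C(C)C)(CC=C(C)C)C(=O)C(=C)C1=O | intermediate
8 | 2-acetyl-6-{[(1R,2R)-1-(chloroacetyl)-5-oxo-2-(phenylselanyl)cyclopentyl]methyl}-3,5-dihydroxy-4,4-bis(3-methylbut-2-en-1-yl)cyclohexa-2,5-dien-1-one | CC(=O)C1=C(O)C(CC=C(C)C)(CC=C(C)C)C(O)=C(C[C@@]2(C(=O)CC[C@H]2[Se]c3ccccc3)C(=O)CCl)C1=O | intermediate
9 | dispiro triketone: (4R,5R)-4-(phenylselanyl)spiro[4.4]nonane-1,6-dione with C-8 as spiro carbon C-6 of ring A; both configurations at that carbon | CC(=O)C1=C(O)C(CC=C(C)C)(CC=C(C)C)C(=O)C2(C[C@@]3(C(=O)CC[C@H]3[Se]c4ccccc4)C(=O)C2)C1=O | intermediate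
10 | ring A spiro (C-1 = C-6′) to (3a′R)-octahydro-1H-indene-1′,4′-dione; both configurations at C-7a′ and C-1 | CC(=O)C1=C(O)C(CC=C(C)C)(CC=C(C)C)C(=O)C2(CC3[C@@H](CCC3=O)C(=O)C2)C1=O | intermediate
11 | (3a′R,4′S)-4′-hydroxy-4′-methyl-1′-oxo analogue of 10; both configurations at C-7a′ and C-1 | CC(=O)C1=C(O)C(CC=C(C)C)(CC=C(C)C)C(=O)C2(CC3[C@@H](CCC3=O)[C@@](C)(O)C2)C1=O | intermediate
12 | (1S,3a′R,4′S,7a′S)-3-acetyl-4,4′-dihydroxy-4′-methyl-5,5-bis(3-methylbut-2-en-1-yl)octahydrospiro[cyclohex-3-ene-1,6′-indene]-1′,2,6-trione | CC(=O)C1=C(O)C(CC=C(C)C)(CC=C(C)C)C(=O)[C@@]2(C[C@H]3[C@@H](CCC3=O)[C@@](C)(O)C2)C1=O | intermediate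
13 | (1S,1′R,3a′R,4′S,7a′S)-3-acetyl-1′,4,4′-trihydroxy-1′,4′-dimethyl-5,5-bis(3-methylbut-2-en-1-yl)octahydrospiro[cyclohex-3-ene-1,6′-indene]-2,6-dione | CC(=O)C1=C(O)C(CC=C(C)C)(CC=C(C)C)C(=O)[C@@]2(C[C@H]3[C@@H](CC[C@@]3(C)O)[C@@](C)(O)C2)C1=O | target

Total step count: 8. Longest linear sequence: 7 steps (steps 1 and 3 to 8 from 1, or steps 2 to 8 from 4).

Steps most likely to fail

Step 3. Enantio- and diastereocontrol may erode through uncatalysed background addition or through too slow epimerisation of the selenide centre, and 3 may be consumed by self-condensation through 7. The fallback sets out from 3 and 6 and returns at 8. The three-component addition is run without chiral catalyst (NaOAc, AcOH, (CH2O)n), which gives 8 together with its enantiomer, ent-8 F1. The acidic ring A enol then allows classical resolution by fractional crystallisation of the diastereomeric cinchonidine salts, and acidification returns enantiopure 8 for step 4.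

Step 6. Chemoselectivity between the two ring ketones may be lost, leading to addition at both carbonyls. The fallback sets out from 10 and returns at 11. The cyclopentanone is masked as its pyrrolidine enamine, the C-1′ pyrrolidine enamine of 10 F2 (pyrrolidine, MgSO4; the five-ring ketone should condense far more readily than the hindered six-ring ketone). MeTi(OiPr)3 is then added to the free six-ring ketone, and aqueous AcOH hydrolyses the enamine to 11.

Step 8. The nucleophile may attack the wrong face of the C-1′ carbonyl if alkoxide delivery does not operate. The fallback sets out from 12 and returns at 13. The ketone is pre-complexed with the bulky Lewis acid methylaluminium bis(2,6-di-tert-butyl-4-methylphenoxide), MeAl(OAr)2, which occupies the more accessible face, and MeLi then attacks from the opposite face (amphiphilic alkylation). Steric control by the Lewis acid replaces chelation control, and no new compound is made.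

Further compounds
F1 | step 3 | ent-8, 2-acetyl-6-{[(1S,2S)-1-(chloroacetyl)-5-oxo-2-(phenylselanyl)cyclopentyl]methyl}-3,5-dihydroxy-4,4-bis(3-methylbut-2-en-1-yl)cyclohexa-2,5-dien-1-one | CC(=O)C1=C(O)C(CC=C(C)C)(CC=C(C)C)C(O)=C(C[C@]2(C(=O)CC[C@@H]2[Se]c3ccccc3)C(=O)CCl)C1=O
F2 | step 6 | C-1′ pyrrolidine enamine (C-1′=C-2′) of 10 | CC(=O)C1=C(O)C(CC=C(C)C)(CC=C(C)C)C(=O)C2(CC3[C@@H](CC=C3N4CCCC4)C(=O)C2)C1=O
F0 | step 8 | none | none
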